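**Plan**

1. Retrosynthesis removes the C4 acetate and the C3 (2S,3S)-epoxyangelate, then cuts C4–C5 (ring A, vinylogous aldol), C7–C11 (cross-coupling) and C10–C1 (conjugate addition). This leaves 3-methylcyclohexenone (ring B), a five-carbon chain from (R)-α-hydroxy-γ-butyrolactone, isopropylzinc bromide and angelic acid.
2. Enabling feature (eudesmane locants, C14 on C10, C15 on C4): C5 is the γ-carbon of the ring B enone C6=C7–C8=O, and C4 is a methyl carbinol carbon tied to C10 through C1–C2–C3. A ring B dienolate can therefore close ring A on a C4 ketone through C5.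
3. Forward: the chain is joined to ring B by asymmetric conjugate addition, ring B is desaturated and isopropylated, ring A is closed (C4–C5), and hydrogenation and the two acylations follow.
4. Base-mediated closure would compete with reversible attack from C9 and with enolisation at C3. The dienolate is therefore used as its through-conjugated silyl dienol ether and the ketone as its dibenzyl ketal (Mukaiyama mode).
5. Stereochemistry: C3 from the chiral pool, C10 from the copper–NHC catalyst, C5 and C4 from C10 through the chair-like closure, C7 by equilibration, the epoxide from a Sharpless epoxidation.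

Key step: step 10

Remark: the sense of induction in step 5 depends on the ligand enantiomer; the enantiomer that adds the chain to the enone face giving (3R)-8 is used.

**Route**

Step 1
Reactants: 1 (3R)-3-hydroxyoxolan-2-one
Product: 2 (3R)-3-(benzyloxy)oxolan-2-one
Conditions: BnOC(=NH)CCl3, TfOH (5 mol%), CH2Cl2–cyclohexane, 0 °C → rt
Reagents that add atoms: benzyl 2,2,2-trichloroacetimidate, ClC(Cl)(Cl)C(=N)OCc1ccccc1
Why: Acid-catalysed O-benzylation with a trichloroacetimidate needs no base, so the α-stereocentre of the lactone is not enolised.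

Step 2
Reactants: 2 (3R)-3-(benzyloxy)oxolan-2-one
Product: 3 (3R)-3-(benzyloxy)-5-hydroxypentan-2-one
Conditions: MeLi (1.05 equiv), THF, −78 °C; AcOH quench at −78 °C
Reagents that add atoms: methyllithium, [Li]C
Why: Mono-addition of an organolithium to a γ-lactone should stop at the lithium lactolate, which is stable at −78 °C and releases the ketone only on quench.

Step 3
Reactants: 3 (3R)-3-(benzyloxy)-5-hydroxypentan-2-one
Product: 4 (3R)-3-(benzyloxy)-5-bromopentan-2-one
Conditions: CBr4, PPh3, CH2Cl2, 0 °C
Reagents that add atoms: carbon tetrabromide, BrC(Br)(Br)Br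
Why: The Appel reaction converts the primary alcohol of the open hydroxy ketone under neutral conditions, which leave the α-stereocentre untouched.

Step 4
Reactants: 4 (3R)-3-(benzyloxy)-5-bromopentan-2-one
Product: 5 (3R)-2,2,3-tris(benzyloxy)-5-bromopentane
Conditions: BnOSiMe3 (2.5 equiv), Me3SiOTf (5 mol%), CH2Cl2, −78 → −30 °C; pyridine quench
Reagents that add atoms: benzyloxytrimethylsilane, C[Si](C)(C)OCc1ccccc1
Why: Ketalisation with an alkoxysilane and catalytic silyl triflate is aprotic and driven by siloxane formation, so the acyclic dibenzyl ketal should form cold without enolisation towards C3; benzyl is chosen so that the C4 oxygen can later be freed by hydrogenolysis.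

Step 5
Reactants: 5 (3R)-2,2,3-tris(benzyloxy)-5-bromopentane; 6 3-methylcyclohex-2-en-1-one
Product: 8 (3R)-3-methyl-3-[(3R)-3,4,4-tris(benzyloxy)pentyl]cyclohexan-1-one, via Grignard reagent 7 (not isolated)
Conditions: Mg, Et2O, 35 °C; then 6, Cu(OTf)2 (3 mol%), chiral imidazolinium salt (N-heterocyclic carbene precursor, 4 mol%), Et2O, 0 °C; aq. NH4Cl
Reagents that add atoms: none
Why: Copper–NHC-catalysed asymmetric conjugate addition of a Grignard reagent to a β-substituted cyclohexenone builds the quaternary C10, with the catalyst choosing the enone face and the remote C3 centre of the reagent acting as a spectator.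

Step 6
Reactants: 8 (3R)-3-methyl-3-[(3R)-3,4,4-tris(benzyloxy)pentyl]cyclohexan-1-one
Product: 10 (5S)-5-methyl-5-[(3R)-3,4,4-tris(benzyloxy)pentyl]cyclohex-2-en-1-one, via trimethylsilyl enol ether 9 (not isolated)
Conditions: LiN(i-Pr)2, Me3SiCl, THF, −78 °C; then Pd(OAc)2 (1.05 equiv), MeCN, rt
Reagents that add atoms: none
Why: In this Saegusa–Ito oxidation the amide base removes a proton from C7, the α-methylene remote from the quaternary carbon, and any C9 silyl enol ether cannot give an enone because C10 bears no hydrogen, so only the C6–C7 enone can form.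

Step 7
Reactants: 10 (5S)-5-methyl-5-[(3R)-3,4,4-tris(benzyloxy)pentyl]cyclohex-2-en-1-one
Product: 11 (5S)-2-iodo-5-methyl-5-[(3R)-3,4,4-tris(benzyloxy)pentyl]cyclohex-2-en-1-one
Conditions: I2, pyridine–CH2Cl2 (1:1), 0 °C → rt
Reagents that add atoms: iodine, II
Why: Pyridine-mediated α-iodination of a cyclic enone (conjugate addition of pyridine, iodination of the enolate, elimination) places iodine on C7 only, and the buffered medium spares the ketal.

Step 8
Reactants: 11 (5S)-2-iodo-5-methyl-5-[(3R)-3,4,4-tris(benzyloxy)pentyl]cyclohex-2-en-1-one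
Product: 12 (5S)-5-methyl-2-(propan-2-yl)-5-[(3R)-3,4,4-tris(benzyloxy)pentyl]cyclohex-2-en-1-one
Conditions: i-PrZnBr (1.5 equiv), PdCl2(dppf) (5 mol%; dppf = 1,1′-bis(diphenylphosphino)ferrocene), THF, rt → 40 °C
Reagents that add atoms: isopropylzinc bromide, CC(C)[Zn]Br
Why: Negishi coupling of an alkenyl iodide with a secondary alkylzinc halide should transfer isopropyl without isomerisation to n-propyl, because the wide-bite-angle diphosphine favours reductive elimination over β-hydride elimination.

Step 9
Reactants: 12 (5S)-5-methyl-2-(propan-2-yl)-5-[(3R)-3,4,4-tris(benzyloxy)pentyl]cyclohex-2-en-1-one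
Product: 14 tert-butyldimethyl({(5R)-5-methyl-2-(propan-2-yl)-5-[(3R)-3,4,4-tris(benzyloxy)pentyl]cyclohexa-1,3-dien-1-yl}oxy)silane, via potassium dienolate 13 (not isolated)
Conditions: KN(SiMe3)2 (0.95 equiv), THF, −78 → 0 °C (equilibration); then t-BuMe2SiCl, 0 °C
Reagents that add atoms: tert-butyldimethylsilyl chloride, CC(C)(C)[Si](C)(C)Cl
Why: Thermodynamic enolate formation followed by O-silylation: with a slight deficit of base the potassium enolates should equilibrate by proton exchange to the through-conjugated dienolate (tetrasubstituted C7=C8 enolate, C5=C6 alkene), which the silyl chloride traps on oxygen; the ketal chain has no acidic hydrogen.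

Step 10
Reactants: 14 tert-butyldimethyl({(5R)-5-methyl-2-(propan-2-yl)-5-[(3R)-3,4,4-tris(benzyloxy)pentyl]cyclohexa-1,3-dien-1-yl}oxy)silane
Product: 15 3α,4α-bis(benzyloxy)-5βH-eudesm-6-en-8-one
Conditions: Me3SiOTf (20 mol%), 2,6-di-tert-butyl-4-methylpyridine (30 mol%), CH2Cl2, −78 → −40 °C; Et3N quench
Reagents that add atoms: none
Why: The silyl triflate ionises the dibenzyl ketal to the C4 oxocarbenium ion, which the through-conjugated silyl dienol ether attacks through its γ-carbon C5, after which the silyl group leaves with the expelled benzyloxy group and the C6=C7–C8=O enone is restored; the closest known reaction type is the Lewis-acid-mediated vinylogous Mukaiyama aldol addition of silyl dienol ethers to acetals and ketals. Ring A closes in a 6-(enolexo)-exo-trig mode, closure through C7 would need an eight-membered ring, and a C9 enolate cannot arise because the dienol ether is regiochemically fixed and no base is present. C5 is controlled by C10: with the side chain pseudo-equatorial on the half-chair of ring B, the chair-like closure forms the new bond pseudo-axially and anti to C14, which gives the cis ring fusion (5βH). C4 is controlled by the same chair, which keeps C15 equatorial and the oxocarbenium oxygen axial so that no methyl group faces C9 in a 1,3-diaxial sense, and the (R)-configured C3 then carries its benzyloxy group equatorially and cis to the new C4 oxygen. The step needs γ- and not α′-reactivity of the ring B enone and an intact C3 centre, and both are secured by storing the extended dienolate as its silyl ether and the ketone as a ketal, so that the bond forms under kinetic, non-basic conditions.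

Step 11
Reactants: 15 3α,4α-bis(benzyloxy)-5βH-eudesm-6-en-8-one
Product: 17 (3R,4S,5S,7R,10R)-3,4-dihydroxyeudesman-8-one, via 7-epimeric diol ketone 16 (not isolated)
Conditions: H2 (1 atm), Pd/C, EtOH, rt; filter; then NaOMe (0.2 equiv), MeOH, rt
Reagents that add atoms: none
Why: Heterogeneous hydrogenation saturates the C6–C7 alkene and hydrogenolyses both benzyl ethers in one operation, and base-mediated epimerisation α to the ketone should then converge C7 on the equatorial 7β-isopropyl (7R) isomer, the arrangement free of a 1,3-diaxial contact with C4.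

Step 12
Reactants: 18 angelic acid [(2Z)-2-methylbut-2-enoic acid]
Product: 19 (2Z)-2-methylbut-2-en-1-ol
Conditions: LiAlH4, Et2O, 0 °C → rt
Reagents that add atoms: none
Why: Hydride reduction of the carboxylic acid gives the allylic alcohol and leaves the Z-trisubstituted alkene untouched.

Step 13
Reactants: 19 (2Z)-2-methylbut-2-en-1-ol
Product: 20 [(2R,3S)-2,3-dimethyloxiran-2-yl]methanol
Conditions: Ti(Oi-Pr)4 (10 mol%), D-(−)-diethyl tartrate (12 mol%), t-BuOOH, 4 Å molecular sieves, CH2Cl2, −20 °C
Reagents that add atoms: tert-butyl hydroperoxide, CC(C)(C)OO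
Why: In the Sharpless asymmetric epoxidation the D-(−)-tartrate catalyst delivers oxygen to the alkene face that gives the (2R,3S)-epoxy alcohol, and the Z geometry fixes the cis relation of CH2OH and the C3 methyl group.

Step 14
Reactants: 20 [(2R,3S)-2,3-dimethyloxiran-2-yl]methanol
Product: 21 (2S,3S)-2,3-dimethyloxirane-2-carboxylic acid
Conditions: RuCl3·xH2O (2 mol%), NaIO4, MeCN–EtOAc–H2O, 0 °C → rt
Reagents that add atoms: sodium periodate, [Na+].[O-]I(=O)(=O)=O; water, O
Why: Ruthenium tetroxide-catalysed oxidation takes the primary epoxy alcohol to the glycidic acid without opening the epoxide, and the C2 descriptor changes from R to S only through the change in substituent priority.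

Step 15
Reactants: 17 (3R,4S,5S,7R,10R)-3,4-dihydroxyeudesman-8-one; 21 (2S,3S)-2,3-dimethyloxirane-2-carboxylic acid
Product: 23 (3R,4S,5S,7R,10R)-4-hydroxy-8-oxoeudesman-3-yl (2S,3S)-2,3-dimethyloxirane-2-carboxylate, via mixed anhydride 22 (not isolated)
Conditions: 21, 2,4,6-Cl3C6H2COCl, Et3N, toluene, rt; then 17, DMAP, toluene, rt
Reagents that add atoms: none
Why: Yamaguchi esterification acylates the equatorial secondary C3 hydroxyl while the axial tertiary C4 hydroxyl stays inert, and acylating C3 first rules out a later tertiary-to-secondary acyl migration.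

Step 16
Reactants: 23 (3R,4S,5S,7R,10R)-4-hydroxy-8-oxoeudesman-3-yl (2S,3S)-2,3-dimethyloxirane-2-carboxylate
Product: 24 (3R,4S,5S,7R,10R)-4-acetoxy-8-oxoeudesman-3-yl (2S,3S)-2,3-dimethyloxirane-2-carboxylate
Conditions: Ac2O (excess), DMAP (2 equiv), Et3N, CH2Cl2, 40 °C
Reagents that add atoms: acetic anhydride, CC(=O)OC(C)=O
Why: DMAP-catalysed (Steglich-type) acyl transfer with excess anhydride should acetylate the tertiary alcohol, while the glycidic ester, the ketone and the equatorial C7 centre are stable to these mildly basic, non-acidic conditions.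

**Compound list**

1 | (3R)-3-hydroxyoxolan-2-one [(R)-α-hydroxy-γ-butyrolactone] | O=C1OCC[C@H]1O | starting material
2 | (3R)-3-(benzyloxy)oxolan-2-one | O=C1OCC[C@H]1OCc1ccccc1 | intermediate
3 | (3R)-3-(benzyloxy)-5-hydroxypentan-2-one (in equilibrium with its cyclic hemiketal) | CC(=O)[C@H](OCc1ccccc1)CCO | intermediate
4 | (3R)-3-(benzyloxy)-5-bromopentan-2-one | CC(=O)[C@H](OCc1ccccc1)CCBr | intermediate
5 | (3R)-2,2,3-tris(benzyloxy)-5-bromopentane | CC(OCc1ccccc1)(OCc1ccccc1)[C@H](OCc1ccccc1)CCBr | intermediate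
6 | 3-methylcyclohex-2-en-1-one | CC1=CC(=O)CCC1 | starting material
7 | [(3R)-3,4,4-tris(benzyloxy)pentyl]magnesium bromide | CC(OCc1ccccc1)(OCc1ccccc1)[C@H](OCc1ccccc1)CC[Mg]Br | intermediate
8 | (3R)-3-methyl-3-[(3R)-3,4,4-tris(benzyloxy)pentyl]cyclohexan-1-one | CC(OCc1ccccc1)(OCc1ccccc1)[C@H](OCc1ccccc1)CC[C@@]1(C)CCCC(=O)C1 | intermediate
9 | trimethyl({(5R)-5-methyl-5-[(3R)-3,4,4-tris(benzyloxy)pentyl]cyclohex-1-en-1-yl}oxy)silane | CC(OCc1ccccc1)(OCc1ccccc1)[C@H](OCc1ccccc1)CC[C@@]1(C)CCC=C(O[Si](C)(C)C)C1 | intermediate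
10 | (5S)-5-methyl-5-[(3R)-3,4,4-tris(benzyloxy)pentyl]cyclohex-2-en-1-one | CC(OCc1ccccc1)(OCc1ccccc1)[C@H](OCc1ccccc1)CC[C@@]1(C)CC=CC(=O)C1 | intermediate
11 | (5S)-2-iodo-5-methyl-5-[(3R)-3,4,4-tris(benzyloxy)pentyl]cyclohex-2-en-1-one | CC(OCc1ccccc1)(OCc1ccccc1)[C@H](OCc1ccccc1)CC[C@@]1(C)CC=C(I)C(=O)C1 | intermediate
12 | (5S)-5-methyl-2-(propan-2-yl)-5-[(3R)-3,4,4-tris(benzyloxy)pentyl]cyclohex-2-en-1-one | CC(OCc1ccccc1)(OCc1ccccc1)[C@H](OCc1ccccc1)CC[C@@]1(C)CC=C(C(C)C)C(=O)C1 | intermediate
13 | potassium (5R)-5-methyl-2-(propan-2-yl)-5-[(3R)-3,4,4-tris(benzyloxy)pentyl]cyclohexa-1,3-dien-1-olate | CC(OCc1ccccc1)(OCc1ccccc1)[C@H](OCc1ccccc1)CC[C@@]1(C)C=CC(C(C)C)=C([O-])C1.[K+] | intermediate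
14 | tert-butyldimethyl({(5R)-5-methyl-2-(propan-2-yl)-5-[(3R)-3,4,4-tris(benzyloxy)pentyl]cyclohexa-1,3-dien-1-yl}oxy)silane | CC(OCc1ccccc1)(OCc1ccccc1)[C@H](OCc1ccccc1)CC[C@@]1(C)C=CC(C(C)C)=C(O[Si](C)(C)C(C)(C)C)C1 | intermediate
15 | 3α,4α-bis(benzyloxy)-5βH-eudesm-6-en-8-one, (3R,4S,5S,10R), cis-fused | O(Cc1ccccc1)[C@]2(C)[C@H](OCc3ccccc3)CC[C@]4(C)CC(=O)C(C(C)C)=C[C@@H]42 | intermediate
16 | (3R,4S,5S,7S,10R)-3,4-dihydroxyeudesman-8-one (7α-isopropyl epimer) | O[C@]1(C)[C@H](O)CC[C@]2(C)CC(=O)[C@H](C(C)C)C[C@@H]21 | intermediate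
17 | (3R,4S,5S,7R,10R)-3,4-dihydroxyeudesman-8-one (3α,4α-diol, 5βH, 7β-isopropyl) | O[C@]1(C)[C@H](O)CC[C@]2(C)CC(=O)[C@@H](C(C)C)C[C@@H]21 | intermediate
18 | angelic acid, (2Z)-2-methylbut-2-enoic acid | C/C=C(/C)C(=O)O | starting material
19 | (2Z)-2-methylbut-2-en-1-ol | C/C=C(/C)CO | intermediate
20 | [(2R,3S)-2,3-dimethyloxiran-2-yl]methanol | OC[C@@]1(C)O[C@H]1C | intermediate
21 | (2S,3S)-2,3-dimethyloxirane-2-carboxylic acid | OC(=O)[C@@]1(C)O[C@H]1C | intermediate
22 | (2S,3S)-2,3-dimethyloxirane-2-carboxylic 2,4,6-trichlorobenzoic anhydride | O=C(OC(=O)c1c(Cl)cc(Cl)cc1Cl)[C@@]1(C)O[C@H]1C | intermediate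
23 | (3R,4S,5S,7R,10R)-4-hydroxy-8-oxoeudesman-3-yl (2S,3S)-2,3-dimethyloxirane-2-carboxylate | O[C@]1(C)[C@H](OC(=O)[C@@]3(C)O[C@H]3C)CC[C@]2(C)CC(=O)[C@@H](C(C)C)C[C@@H]21 | intermediate
24 | (3R,4S,5S,7R,10R)-4-acetoxy-8-oxoeudesman-3-yl (2S,3S)-2,3-dimethyloxirane-2-carboxylate (CNP0221066.1) | CC(=O)O[C@]1(C)[C@H](OC(=O)[C@@]2(C)O[C@H]2C)CC[C@]2(C)CC(=O)[C@@H](C(C)C)C[C@@H]21 | target

**Totals and risks**

Total step count: 16. Longest linear sequence: 13 steps (steps 1–11, 15 and 16); steps 12–14 form the side branch to acid 21.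

Steps most likely to fail:

1. Step 10. The ketal may ionise without ring closure (loss of a benzyloxy group to an enol ether, or protodesilylation of the dienol ether), or closure may pass through a non-chair arrangement and erode the C4 configuration. The fallback sets out from 12 and forms the same bond under Brønsted-base control. Brief hydrolysis of the dibenzyl ketal (0.5 M HCl, THF, 0 °C) gives the diketone (5S)-5-[(3R)-3-(benzyloxy)-4-oxopentyl]-5-methyl-2-(propan-2-yl)cyclohex-2-en-1-one F1. Treatment with t-BuOK (0.3 equiv) in t-BuOH–THF at 0 °C then closes ring A by the reversible intramolecular vinylogous aldol addition, giving the ketol 3α-benzyloxy-4α-hydroxy-5βH-eudesm-6-en-8-one F2. F2 is hydrogenated, debenzylated and equilibrated under the conditions of step 11, which rejoins the route at 17. This variant must contend with reversible closure from C9 and with enolisation towards C3, which is why it is the reserve.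

2. Step 16. Acyl transfer to the hindered axial tertiary hydroxyl may be too slow, and forcing it may open the epoxide. The fallback sets out from 17 and puts the acetate on before the epoxy acid. Trimethyl orthoacetate with catalytic pyridinium p-toluenesulfonate (CH2Cl2, rt) gives the cyclic 3,4-orthoacetate F3. Opening in 80% aqueous acetic acid at rt, which leaves the acyl group on the axial oxygen, gives the 4-acetate 3-alcohol (3R,4S,5S,7R,10R)-4-acetoxy-3-hydroxyeudesman-8-one F4. Yamaguchi esterification of F4 with 21 (through 22, DMAP, toluene, 0 °C, kept short to outrun acetyl migration) gives 24.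

3. Step 5. Conversion or enantioselectivity may be low because the three ether oxygens of the Grignard reagent compete for magnesium and copper. The fallback sets out from 5 and exchanges the roles of the two carbon groups. Grignard reagent 7 is added in a 1,2-sense to commercial 3-ethoxycyclohex-2-en-1-one to give the carbinol 3-ethoxy-1-[(3R)-3,4,4-tris(benzyloxy)pentyl]cyclohex-2-en-1-ol F5. Buffered acidic work-up (aqueous oxalic acid, 0 °C) effects the Stork–Danheiser transposition to 3-[(3R)-3,4,4-tris(benzyloxy)pentyl]cyclohex-2-en-1-one F6. Copper-catalysed asymmetric conjugate addition of Me3Al (copper thiophene-2-carboxylate Cu(O2CC4H3S), chiral phosphoramidite ligand, Et2O, −30 °C) then installs the C14 methyl group and returns 8.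

**Further compounds**

F1 | step 10 | (5S)-5-[(3R)-3-(benzyloxy)-4-oxopentyl]-5-methyl-2-(propan-2-yl)cyclohex-2-en-1-one | CC(=O)[C@H](OCc1ccccc1)CC[C@@]1(C)CC=C(C(C)C)C(=O)C1
F2 | step 10 | 3α-benzyloxy-4α-hydroxy-5βH-eudesm-6-en-8-one | O[C@]1(C)[C@H](OCc2ccccc2)CC[C@]2(C)CC(=O)C(C(C)C)=C[C@@H]21
F3 | step 16 | cyclic 3,4-(1-methoxyethylidene) orthoacetate of 17 | O3[C@]1(C)[C@H](OC3(C)OC)CC[C@]2(C)CC(=O)[C@@H](C(C)C)C[C@@H]21
F4 | step 16 | (3R,4S,5S,7R,10R)-4-acetoxy-3-hydroxyeudesman-8-one | CC(=O)O[C@]1(C)[C@H](O)CC[C@]2(C)CC(=O)[C@@H](C(C)C)C[C@@H]21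
F5 | step 5 | 3-ethoxy-1-[(3R)-3,4,4-tris(benzyloxy)pentyl]cyclohex-2-en-1-ol | CC(OCc1ccccc1)(OCc1ccccc1)[C@H](OCc1ccccc1)CCC1(O)CCCC(OCC)=C1
F6 | step 5 | 3-[(3R)-3,4,4-tris(benzyloxy)pentyl]cyclohex-2-en-1-one | CC(OCc1ccccc1)(OCc1ccccc1)[C@H](OCc1ccccc1)CCC1=CC(=O)CCC1
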